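Lactone numbering: O1, C2 (C=O), C3 (=CH2), C4 (CO2H), C5; side chain C6–C20 with the carbinol at C19. The retrosynthesis first lowers the C4 carboxyl to a silylated CH2OH. It then cuts O1–C2 and C2–C3 together, which removes C2 as carbon monoxide.
Enabling feature: in the single five-membered ring, the run O1–C2(=O)–C3(=CH2) is one CO lodged between the C5 oxygen and the inner carbon of a terminal ethynyl group on C4. The open form is therefore a but-3-yn-1-ol.
Further cuts: C3–C4 (alkynyl anion on a trans-2,3-epoxy alcohol), C5–C6 (acetylide on a primary bromide), C17–C18 (Grignard reagent on an epoxide).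
Forward order: C5–C6, C17–C18, alkyne to E-alkene to epoxide, C3–C4, closure of the only ring, oxidation of the C4 arm, release of the C19 hydroxyl.
Stereochemistry: C19 is bought in (S)-propylene oxide. C5 is set by a Sharpless epoxidation with (+)-diethyl L-tartrate, and C4 by SN2 inversion at the epoxide. The resulting syn pair becomes the cis-lactone.

Key step: step 10

Assumption: O-silylated propargyl alcohol 1 is taken as a purchasable compound; it is otherwise one silylation away from propargyl alcohol. TBS = tert-butyldimethylsilyl, TBDPS = tert-butyldiphenylsilyl.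

Step 1
Reactants: 1 tert-butyldimethyl(prop-2-yn-1-yloxy)silane; 2 1,12-dibromododecane
Product: 4 [(15-bromopentadec-2-yn-1-yl)oxy](tert-butyl)dimethylsilane, via lithium acetylide 3 (not isolated)
Conditions: n-BuLi, THF, −78 °C; then 2 (3 equiv), DMPU, −78 °C → rt
Reagents that add atoms: none
Why: SN2 alkylation of a lithium acetylide by a primary bromide in THF–DMPU is standard, and the excess of the symmetrical dibromide should hold double substitution down while the surplus 2 is recovered.

Step 2
Reactants: 4 [(15-bromopentadec-2-yn-1-yl)oxy](tert-butyl)dimethylsilane; 5 (S)-propylene oxide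
Product: 7 (2S)-18-[(tert-butyldimethylsilyl)oxy]octadec-16-yn-2-ol, via alkylmagnesium bromide 6 (not isolated)
Conditions: Mg, THF, rt → 40 °C; then CuI (10 mol %), 5, THF, −30 → 0 °C; aq NH4Cl
Reagents that add atoms: none
Why: The copper-catalysed Grignard opening of a monosubstituted epoxide takes place at the CH2 terminus (SN2), so the C–O bond at the stereocentre stays intact and C19 keeps the S configuration of 5, while the internal alkyne with its poor silyloxy leaving group should not compete in THF below 0 °C.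

Step 3
Reactants: 7 (2S)-18-[(tert-butyldimethylsilyl)oxy]octadec-16-yn-2-ol
Product: 8 (17S)-1-[(tert-butyldimethylsilyl)oxy]-17-[(tert-butyldiphenylsilyl)oxy]octadec-2-yne
Conditions: TBDPSCl, imidazole, DMAP (cat.), DMF, rt
Reagents that add atoms: tert-butyl(chloro)diphenylsilane (TBDPSCl), CC(C)(C)[Si](Cl)(c1ccccc1)c1ccccc1
Why: Imidazole-promoted silylation of an unhindered secondary alcohol is routine, and the acid-stable TBDPS group is chosen so that both later TBS cleavages can be run without touching C19.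

Step 4
Reactants: 8 (17S)-1-[(tert-butyldimethylsilyl)oxy]-17-[(tert-butyldiphenylsilyl)oxy]octadec-2-yne
Product: 9 (17S)-17-[(tert-butyldiphenylsilyl)oxy]octadec-2-yn-1-ol
Conditions: camphorsulfonic acid (10 mol %), MeOH–CH2Cl2 1:1, 0 °C
Reagents that add atoms: none
Why: Acid-catalysed methanolysis of silyl ethers distinguishes sharply between a primary TBS ether and a secondary TBDPS ether, so only the propargylic hydroxyl should be released.

Step 5
Reactants: 9 (17S)-17-[(tert-butyldiphenylsilyl)oxy]octadec-2-yn-1-ol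
Product: 10 (2E,17S)-17-[(tert-butyldiphenylsilyl)oxy]octadec-2-en-1-ol
Conditions: NaAlH2(OCH2CH2OMe)2, THF, 0 °C → rt; aq potassium sodium tartrate
Reagents that add atoms: none
Why: Hydroxyl-directed trans-hydroalumination of a propargylic alcohol followed by protonolysis is the standard way to an E-allylic alcohol, and the remote silyl ether is inert to the hydride at this temperature.

Step 6
Reactants: 10 (2E,17S)-17-[(tert-butyldiphenylsilyl)oxy]octadec-2-en-1-ol
Product: 11 {(2S,3S)-3-[(14S)-14-[(tert-butyldiphenylsilyl)oxy]pentadecyl]oxiran-2-yl}methanol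
Conditions: Ti(OiPr)4 (10 mol %), (+)-diethyl L-tartrate (12 mol %), t-BuOOH, 4 Å molecular sieves, CH2Cl2, −20 °C
Reagents that add atoms: tert-butyl hydroperoxide, CC(C)(C)OO
Why: In the Sharpless asymmetric epoxidation the L-tartrate catalyst delivers oxygen to the face of an E-allylic alcohol that gives the (2S,3S)-trans-epoxide, which fixes the future C5 as S and sets up the future C4 for inversion.

Step 7
Reactants: 11 {(2S,3S)-3-[(14S)-14-[(tert-butyldiphenylsilyl)oxy]pentadecyl]oxiran-2-yl}methanol; 12 trimethylsilylacetylene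
Product: 15 (2R,3S,17S)-17-[(tert-butyldiphenylsilyl)oxy]-2-[(trimethylsilyl)ethynyl]octadecane-1,3-diol, via lithium acetylide 13 (not isolated), via lithium alkynylaluminate 14 (not isolated)
Conditions: 12 (4 equiv), n-BuLi (4 equiv), toluene, 0 °C; AlMe3 (4 equiv), 0 °C; then 11, 0 °C → rt; aq potassium sodium tartrate
Reagents that add atoms: none
Why: Lithium alkynyl(trialkyl)aluminates are known to open trans-2,3-epoxy alcohols at C2 to give 1,3-diols, because the C1 alkoxide binds aluminium and holds the alkynyl group next to the proximal epoxide carbon, and the SN2 attack inverts that carbon (future C4) while the C–O bond of the future C5 is left untouched.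

Step 8
Reactants: 15 (2R,3S,17S)-17-[(tert-butyldiphenylsilyl)oxy]-2-[(trimethylsilyl)ethynyl]octadecane-1,3-diol
Product: 16 (2R,3S,17S)-17-[(tert-butyldiphenylsilyl)oxy]-2-ethynyloctadecane-1,3-diol
Conditions: K2CO3 (cat.), MeOH, rt
Reagents that add atoms: none
Why: Carbonate-catalysed protodesilylation of an alkynylsilane in methanol is fast at room temperature and leaves the oxygen-bound silyl group and both new stereocentres alone.

Step 9
Reactants: 16 (2R,3S,17S)-17-[(tert-butyldiphenylsilyl)oxy]-2-ethynyloctadecane-1,3-diol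
Product: 17 (2R,3S,17S)-1-[(tert-butyldimethylsilyl)oxy]-17-[(tert-butyldiphenylsilyl)oxy]-2-ethynyloctadecan-3-ol
Conditions: TBSCl (1.05 equiv), imidazole, CH2Cl2, 0 °C
Reagents that add atoms: tert-butyl(chloro)dimethylsilane (TBSCl), CC(C)(C)[Si](C)(C)Cl
Why: In this sterically controlled monosilylation of a 1,3-diol the primary hydroxyl reacts much faster than the secondary one next to the branched carbon, which leaves the C5 hydroxyl free for the carbonylation.

Step 10
Reactants: 17 (2R,3S,17S)-1-[(tert-butyldimethylsilyl)oxy]-17-[(tert-butyldiphenylsilyl)oxy]-2-ethynyloctadecan-3-ol; 18 carbon monoxide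
Product: 19 (4R,5S)-4-{[(tert-butyldimethylsilyl)oxy]methyl}-5-[(14S)-14-[(tert-butyldiphenylsilyl)oxy]pentadecyl]-3-methylideneoxolan-2-one (cis)
Conditions: PdCl2 (10 mol %), thiourea (20 mol %), CO (3 atm), dry acetone, 50 °C
Reagents that add atoms: none
Why: The C5 hydroxyl and CO should turn the thiourea-ligated PdCl2 into an alkoxycarbonyl complex of divalent palladium with release of HCl, the Pd–acyl bond then adds syn across the ethynyl group so that C2 bonds to the inner alkyne carbon C3, and protonolysis of the vinyl–palladium bond by the HCl leaves the exo-methylene group and returns the catalyst. The closest known reaction type is the palladium-catalysed cyclocarbonylation of but-3-yn-1-ols to α-methylene-γ-butyrolactones, of which 17 is a plain acyclic member. The one ring formed (O1–C2–C3–C4–C5) closes by a 5-exo-dig acylpalladation. No stereocentre is created: C4 and C5 enter unchanged from 17, and their syn relation becomes the cis ring because the base-free medium touches neither centre. The step needs chemoselectivity between two homopropargylic oxygens, which the silyl ether on the C4 hydroxymethyl group secures by leaving only the C5 hydroxyl able to capture CO on palladium. Dry acetone is used to keep that silyl ether in place.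

Step 11
Reactants: 19 (4R,5S)-4-{[(tert-butyldimethylsilyl)oxy]methyl}-5-[(14S)-14-[(tert-butyldiphenylsilyl)oxy]pentadecyl]-3-methylideneoxolan-2-one
Product: 20 (4R,5S)-5-[(14S)-14-[(tert-butyldiphenylsilyl)oxy]pentadecyl]-4-(hydroxymethyl)-3-methylideneoxolan-2-one
Conditions: AcOH–THF–H2O 3:1:1, rt
Reagents that add atoms: none
Why: Mild aqueous-acid hydrolysis cleaves a primary TBS ether while the secondary TBDPS ether, the lactone and the exo-methylene group are tolerated, and the absence of base and of an alcohol solvent should prevent acyl migration to the new primary hydroxyl.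

Step 12
Reactants: 20 (4R,5S)-5-[(14S)-14-[(tert-butyldiphenylsilyl)oxy]pentadecyl]-4-(hydroxymethyl)-3-methylideneoxolan-2-one
Product: 22 (2S,3S)-2-[(14S)-14-[(tert-butyldiphenylsilyl)oxy]pentadecyl]-4-methylidene-5-oxooxolane-3-carboxylic acid, via aldehyde 21 (not isolated)
Conditions: TEMPO (20 mol %), PhI(OAc)2 (2.5 equiv), MeCN–H2O 1:1, 0 °C → rt
Reagents that add atoms: water, O
Why: The oxoammonium oxidation (TEMPO/PhI(OAc)2 in aqueous acetonitrile) takes a primary alcohol through the aldehyde hydrate to the acid in a weakly acidic, base-free medium, which should keep the C4–H of the transient β,γ-unsaturated aldehyde from enolising, and the electron-poor alkene is not attacked.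

Step 13
Reactants: 22 (2S,3S)-2-[(14S)-14-[(tert-butyldiphenylsilyl)oxy]pentadecyl]-4-methylidene-5-oxooxolane-3-carboxylic acid
Product: 23 (2S,3S)-2-[(14S)-14-hydroxypentadecyl]-4-methylidene-5-oxooxolane-3-carboxylic acid
Conditions: HF·pyridine (excess), THF, 0 °C → rt, plastic vessel
Reagents that add atoms: none
Why: Fluoride-driven cleavage of the Si–O bond in an acidic medium removes the TBDPS group without the base that would move the exocyclic double bond into the ring or epimerise C4.

Compound list
1 | tert-butyldimethyl(prop-2-yn-1-yloxy)silane | C#CCO[Si](C)(C)C(C)(C)C | starting material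
2 | 1,12-dibromododecane | BrCCCCCCCCCCCCBr | starting material
3 | {3-[(tert-butyldimethylsilyl)oxy]prop-1-yn-1-yl}lithium (not isolated) | [Li]C#CCO[Si](C)(C)C(C)(C)C | intermediate
4 | [(15-bromopentadec-2-yn-1-yl)oxy](tert-butyl)dimethylsilane | BrCCCCCCCCCCCCC#CCO[Si](C)(C)C(C)(C)C | intermediate
5 | (S)-propylene oxide | C[C@H]1CO1 | starting material
6 | {15-[(tert-butyldimethylsilyl)oxy]pentadec-13-yn-1-yl}magnesium bromide (not isolated) | Br[Mg]CCCCCCCCCCCCC#CCO[Si](C)(C)C(C)(C)C | intermediate
7 | (2S)-18-[(tert-butyldimethylsilyl)oxy]octadec-16-yn-2-ol | CC(C)(C)[Si](C)(C)OCC#CCCCCCCCCCCCCC[C@H](C)O | intermediate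
8 | (17S)-1-[(tert-butyldimethylsilyl)oxy]-17-[(tert-butyldiphenylsilyl)oxy]octadec-2-yne | CC(C)(C)[Si](C)(C)OCC#CCCCCCCCCCCCCC[C@H](C)O[Si](c1ccccc1)(c1ccccc1)C(C)(C)C | intermediate
9 | (17S)-17-[(tert-butyldiphenylsilyl)oxy]octadec-2-yn-1-ol | OCC#CCCCCCCCCCCCCC[C@H](C)O[Si](c1ccccc1)(c1ccccc1)C(C)(C)C | intermediate
10 | (2E,17S)-17-[(tert-butyldiphenylsilyl)oxy]octadec-2-en-1-ol | OC/C=C/CCCCCCCCCCCCC[C@H](C)O[Si](c1ccccc1)(c1ccccc1)C(C)(C)C | intermediate
11 | {(2S,3S)-3-[(14S)-14-[(tert-butyldiphenylsilyl)oxy]pentadecyl]oxiran-2-yl}methanol | OC[C@@H]1O[C@H]1CCCCCCCCCCCCC[C@H](C)O[Si](c1ccccc1)(c1ccccc1)C(C)(C)C | intermediate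
12 | trimethylsilylacetylene | C#C[Si](C)(C)C | starting material
13 | lithium (trimethylsilyl)acetylide (not isolated) | [Li]C#C[Si](C)(C)C | intermediate
14 | lithium trimethyl[(trimethylsilyl)ethynyl]aluminate (not isolated) | [Li+].C[Al-](C)(C)C#C[Si](C)(C)C | intermediate
15 | (2R,3S,17S)-17-[(tert-butyldiphenylsilyl)oxy]-2-[(trimethylsilyl)ethynyl]octadecane-1,3-diol | O[C@@H](CCCCCCCCCCCCC[C@H](C)O[Si](c1ccccc1)(c1ccccc1)C(C)(C)C)[C@H](C#C[Si](C)(C)C)CO | intermediate
16 | (2R,3S,17S)-17-[(tert-butyldiphenylsilyl)oxy]-2-ethynyloctadecane-1,3-diol | O[C@@H](CCCCCCCCCCCCC[C@H](C)O[Si](c1ccccc1)(c1ccccc1)C(C)(C)C)[C@H](C#C)CO | intermediate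
17 | (2R,3S,17S)-1-[(tert-butyldimethylsilyl)oxy]-17-[(tert-butyldiphenylsilyl)oxy]-2-ethynyloctadecan-3-ol | O[C@@H](CCCCCCCCCCCCC[C@H](C)O[Si](c1ccccc1)(c1ccccc1)C(C)(C)C)[C@H](C#C)CO[Si](C)(C)C(C)(C)C | intermediate
18 | carbon monoxide | [C-]#[O+] | starting material
19 | (4R,5S)-4-{[(tert-butyldimethylsilyl)oxy]methyl}-5-[(14S)-14-[(tert-butyldiphenylsilyl)oxy]pentadecyl]-3-methylideneoxolan-2-one | C=C1C(=O)O[C@@H](CCCCCCCCCCCCC[C@H](C)O[Si](c2ccccc2)(c2ccccc2)C(C)(C)C)[C@H]1CO[Si](C)(C)C(C)(C)C | intermediate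
20 | (4R,5S)-5-[(14S)-14-[(tert-butyldiphenylsilyl)oxy]pentadecyl]-4-(hydroxymethyl)-3-methylideneoxolan-2-one | C=C1C(=O)O[C@@H](CCCCCCCCCCCCC[C@H](C)O[Si](c2ccccc2)(c2ccccc2)C(C)(C)C)[C@H]1CO | intermediate
21 | (2S,3S)-2-[(14S)-14-[(tert-butyldiphenylsilyl)oxy]pentadecyl]-4-methylidene-5-oxooxolane-3-carbaldehyde (not isolated) | C=C1C(=O)O[C@@H](CCCCCCCCCCCCC[C@H](C)O[Si](c2ccccc2)(c2ccccc2)C(C)(C)C)[C@H]1C=O | intermediate
22 | (2S,3S)-2-[(14S)-14-[(tert-butyldiphenylsilyl)oxy]pentadecyl]-4-methylidene-5-oxooxolane-3-carboxylic acid | C=C1C(=O)O[C@@H](CCCCCCCCCCCCC[C@H](C)O[Si](c2ccccc2)(c2ccccc2)C(C)(C)C)[C@H]1C(=O)O | intermediate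
23 | (2S,3S)-2-[(14S)-14-hydroxypentadecyl]-4-methylidene-5-oxooxolane-3-carboxylic acid | C=C1C(=O)O[C@@H](CCCCCCCCCCCCC[C@H](C)O)[C@H]1C(=O)O | target

Total step count: 13. Longest linear sequence: 13 (steps 1–13; no fragment is built separately).

Steps most likely to fail

Step 10. Three processes may interfere.
- The palladium chloride/HCl medium may strip the primary silyl ether before ring closure, so that the wrong hydroxyl captures CO.
- A palladium hydride may move the exocyclic double bond into the ring.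
- The catalyst may decay to zerovalent palladium through alkyne oligomerisation.

The fallback sets out from 17 and comes back at 19, and it builds the ring without CO. Anti-Markovnikov hydroboration of the ethynyl group with Cy2BH (one extra equivalent for the hydroxyl) and oxidation with NaBO3·4H2O turn the terminal alkyne carbon into an aldehyde. This aldehyde closes on the C5 hydroxyl to the γ-lactol F1. TEMPO/PhI(OAc)2 in CH2Cl2 oxidises it to the saturated cis-lactone F2. LiN(iPr)2 at −78 °C followed by dimethylmethyleneammonium iodide gives the Mannich base F3, and MeI gives the ammonium iodide F4. Aqueous NaHCO3 then eliminates the amine to give 19. In this variant the former terminal alkyne carbon becomes C2 and the methylene carbon comes from the iminium salt. C4 is never enolisable.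

Step 7. Regiocontrol may be eroded by attack of the alkynyl group at the distal epoxide carbon, or by alkoxide-induced Payne migration of the epoxide before opening.

The fallback sets out from 11 and comes back at 16. It replaces the alkynyl transfer by a copper-mediated vinyl transfer and a one-carbon homologation.
- CH2=CHMgBr with CuI in THF–Et2O at −40 °C, a combination known to favour C2 of 2,3-epoxy alcohols, gives with inversion the vinyl diol F5.
- 2,2-Dimethoxypropane with pyridinium tosylate gives the trans-4,5-disubstituted acetonide F6.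
- Ozonolysis with PPh3 work-up gives the equatorial, configurationally stable aldehyde F7.
- Dimethyl (1-diazo-2-oxopropyl)phosphonate with K2CO3 in MeOH (Ohira–Bestmann homologation) gives the ethynyl acetonide F8.
- Aqueous AcOH releases 16.

Step 12. The transient aldehyde may enolise. This would epimerise C4 towards the trans series or draw the exocyclic double bond into conjugation before the second oxidation takes place.

The fallback sets out from 20 and comes back at 22. It masks the alkene so that the aldehyde is no longer β,γ-unsaturated. Conjugate addition of Me2NH in THF gives the amino alcohol F9. CrO3/H2SO4 in acetone at 0 °C, with the amine protected as its ammonium ion, gives the amino acid F10. MeI with KHCO3 in MeOH gives the betaine F11, which loses its amine by β-elimination under the same mild conditions. Acidification then gives 22.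

Further compounds
F1 | step 10 | (4R,5S)-4-{[(tert-butyldimethylsilyl)oxy]methyl}-5-[(14S)-14-[(tert-butyldiphenylsilyl)oxy]pentadecyl]oxolan-2-ol (both anomers) | C1C(O)O[C@@H](CCCCCCCCCCCCC[C@H](C)O[Si](c2ccccc2)(c2ccccc2)C(C)(C)C)[C@H]1CO[Si](C)(C)C(C)(C)C
F2 | step 10 | (4R,5S)-4-{[(tert-butyldimethylsilyl)oxy]methyl}-5-[(14S)-14-[(tert-butyldiphenylsilyl)oxy]pentadecyl]oxolan-2-one | C1C(=O)O[C@@H](CCCCCCCCCCCCC[C@H](C)O[Si](c2ccccc2)(c2ccccc2)C(C)(C)C)[C@H]1CO[Si](C)(C)C(C)(C)C
F3 | step 10 | (4R,5S)-4-{[(tert-butyldimethylsilyl)oxy]methyl}-3-[(dimethylamino)methyl]-5-[(14S)-14-[(tert-butyldiphenylsilyl)oxy]pentadecyl]oxolan-2-one (C3 left open) | CN(C)CC1C(=O)O[C@@H](CCCCCCCCCCCCC[C@H](C)O[Si](c2ccccc2)(c2ccccc2)C(C)(C)C)[C@H]1CO[Si](C)(C)C(C)(C)C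
F4 | step 10 | trimethylammonium iodide derived from F3 (C3 left open) | C[N+](C)(C)CC1C(=O)O[C@@H](CCCCCCCCCCCCC[C@H](C)O[Si](c2ccccc2)(c2ccccc2)C(C)(C)C)[C@H]1CO[Si](C)(C)C(C)(C)C.[I-]
F5 | step 7 | (2R,3S,17S)-17-[(tert-butyldiphenylsilyl)oxy]-2-ethenyloctadecane-1,3-diol | O[C@@H](CCCCCCCCCCCCC[C@H](C)O[Si](c1ccccc1)(c1ccccc1)C(C)(C)C)[C@H](C=C)CO
F6 | step 7 | (4S,5R)-5-ethenyl-2,2-dimethyl-4-[(14S)-14-[(tert-butyldiphenylsilyl)oxy]pentadecyl]-1,3-dioxane | C=C[C@@H]1COC(C)(C)O[C@H]1CCCCCCCCCCCCC[C@H](C)O[Si](c1ccccc1)(c1ccccc1)C(C)(C)C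
F7 | step 7 | (4S,5R)-2,2-dimethyl-4-[(14S)-14-[(tert-butyldiphenylsilyl)oxy]pentadecyl]-1,3-dioxane-5-carbaldehyde | O=C[C@@H]1COC(C)(C)O[C@H]1CCCCCCCCCCCCC[C@H](C)O[Si](c1ccccc1)(c1ccccc1)C(C)(C)C
F8 | step 7 | (4S,5R)-5-ethynyl-2,2-dimethyl-4-[(14S)-14-[(tert-butyldiphenylsilyl)oxy]pentadecyl]-1,3-dioxane | C#C[C@@H]1COC(C)(C)O[C@H]1CCCCCCCCCCCCC[C@H](C)O[Si](c1ccccc1)(c1ccccc1)C(C)(C)C
F9 | step 12 | (4R,5S)-3-[(dimethylamino)methyl]-4-(hydroxymethyl)-5-[(14S)-14-[(tert-butyldiphenylsilyl)oxy]pentadecyl]oxolan-2-one (C3 left open) | CN(C)CC1C(=O)O[C@@H](CCCCCCCCCCCCC[C@H](C)O[Si](c2ccccc2)(c2ccccc2)C(C)(C)C)[C@H]1CO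
F10 | step 12 | (2S,3S)-4-[(dimethylamino)methyl]-5-oxo-2-[(14S)-14-[(tert-butyldiphenylsilyl)oxy]pentadecyl]oxolane-3-carboxylic acid (C4 of the oxolane left open) | CN(C)CC1C(=O)O[C@@H](CCCCCCCCCCCCC[C@H](C)O[Si](c2ccccc2)(c2ccccc2)C(C)(C)C)[C@H]1C(=O)O
F11 | step 12 | trimethylammonio carboxylate (betaine) derived from F10 | C[N+](C)(C)CC1C(=O)O[C@@H](CCCCCCCCCCCCC[C@H](C)O[Si](c2ccccc2)(c2ccccc2)C(C)(C)C)[C@H]1C(=O)[O-]
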